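A half-life of 150 min is the number to carry from Tuesday's run: it is the loss half-life of Q, the time in which Q falls to half at the pace it keeps between two readings, read as a reading from Q at 20.0 min and 80.0 min. Hold it against your stopping time at Tuesday's temperature and you have a first guess at whether that flask is still moving.

| setting | Wednesday's | Tuesday's | noon | winter | dusk | dawn |
|---|---|---|---|---|---|---|
| Z | 0.14 M | 0.20 M | 0.27 M | 0.27 M | 0.27 M | 0.27 M |
| X | 0.675 M | 0.675 M | 0.675 M | 0.675 M | 0.675 M | 0.675 M |
| temperature | 25 °C | 55 °C | 80 °C | 30 °C |  | 55 °C |
| remark | run made earlier | run made earlier |  |  | at 30 °C until 8.0 min, from then on at 80 °C |  |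
| time |  |  | 40 min | 40 min | 40 min | 40 min |

- Wednesday's (time / min: Q / %, Z / %): 80.0: 96.5, 3.1; 150: 97.7, 0.4; 240: 96.5, 0.4; 300: 96.4, 0; 360: 95.2, 0.7
- Tuesday's (time / min: Q / %, Z / %): 6.00: 92.4, 4.4; 20.0: 88.6, 0; 40.0: 80.8, 0; 50.0: 77.4, 0.5; 80.0: 67.1, 0.1

(each reading ± 0.5 percentage points)

- a reading or a percentage of Q counts all its forms, free or not

- the best flask by amount of Q, in percent of the Z charged; "all alike" if 1.5 percentage points covers them all (noon / winter / dusk / dawn / all alike)
- amount of Q at the end, in percent of the Z charged, noon
- amount of Q at the end, in percent of the Z charged, winter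
- amount of Q at the end, in percent of the Z charged, dusk
- amount of Q at the end, in percent of the Z charged, dawn

Put the clocks in order, fastest first, and take them as rough: Wednesday's run was charged with 0.14 M of Z and Tuesday's with 0.20 M. On Tuesday's first reading Z has a half-life near 1.33 min, so Z is turned long before Q falls. On Wednesday's first reading Z takes about 16.0 min, and that run's Q readings give a loss half-life of about 5620 min, poorly held within the scatter. Going from Wednesday's run to Tuesday's, with both temperature and charge changed, shortens the loss clock by a factor of 37.5, but the Z clock by 12.0.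

So I expect control to change hands as you warm. Winter's temperature is near Wednesday's, and I expect what you miss there to be Z not yet turned: by my reckoning Wednesday's clock leaves 17.7% of the charge after 40 min, and winter is warmer. Dawn has Tuesday's temperature, where the Z clock is shorter than 40 min, so I expect what you miss there to be Q lost; from Tuesday's 88.6% at 20.0 min I reckon 80.8% for dawn, though dawn's charge is larger. The step from Tuesday's temperature to noon's is smaller than the one from Wednesday's, but one more factor of that size brings the loss half-life to 4.00 min, shorter than 40 min, so I put noon past the crossing.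

The forecast, reading “Q decaying first-order after formation”, gives noon 6%, winter 90%, dusk 10.5% and dawn 80.5%, and names winter as best. I share that choice.

The flasks give noon 51.1%, winter 95.8%, dusk 51.5% and dawn 85.4%, so winter holds most Q.

    Z + X → Q, rate k1*[Z]^1.5*[X]^0.5 (k = 0.310 L mol⁻¹ s⁻¹, Ea = 60.0 kJ mol⁻¹)
    E ⇌ Q, rate k2*(cs2 - [Q]) while solid is left; crystals form when [Q] > cs2 (solubility = 0.160 M, k = 0.980 s⁻¹)
    Q ⇌ G (K = 0.920, k = 0.00170 s⁻¹, Ea = 108 kJ mol⁻¹, ΔH = −24.0 kJ mol⁻¹)
    Z + Q → D (k = 0.00390 L mol⁻¹ s⁻¹, Ea = 88.0 kJ mol⁻¹)
    (constants at 80 °C)

Noon parts furthest from the forecast: its Q stands at 52.4% after 20.0 min and 51.1% after 40.0 min, beside G at 47.0%, which is thermodynamic control, and in noon dissolved Q and G relax, by that step alone and both ways together, with a half-life of 3.26 min, short against 40 min. Ten times the time leaves noon at 51.1% and dusk at 51.4%. Winter goes from 95.8% to 94.1% in that time. Dawn, at Tuesday's temperature, where the half-life read was 150 min, longer than 40 min, has not come to rest: after 400 min its Q is 38.3% and its G 60.8%.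

(The numbers in the tables are calculated on assumed constants.)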